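Readings and results were generated by integration from invented constants; scatter was added.

Target comes slowly at first in the teal and ochre flasks, then fast, and that lag has to be carried over to heavier loadings of solid substrate.

| flask | solid substrate | coupling partner | remark | time |
|---|---|---|---|---|
| teal | 0.25 M | 1.4 equiv | run made earlier |  |
| ochre | 0.25 M | 1.8 equiv | run made earlier |  |
| north-west | 0.25 M | 0.900 equiv |  | 30 min |
| south-west | 0.50 M | 0.900 equiv |  | 30 min |
| north-east | 1.0 M | 0.900 equiv |  | 30 min |

- teal (time / min: target / %): 1.33: 1; 2.50: 0; 5.00: 4; 10.0: 8; 20.0: 28
- ochre (time / min: target / %): 1.50: 1; 5.00: 2; 8.00: 9; 12.0: 16; 20.0: 35

(standard deviation of a reading: 1.5 percentage points)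

- solid, in amounts per volume of the solution: solid substrate
- at the start none of the solid substrate is in solution
- a reading or a percentage of target counts all its forms, free or not
- the concentration of target that is asked is that of its free form alone
- "hardly changes" means that all values lie within two and a half points (for a concentration: within two and a half percent of the largest)

* [target] (only what is free in solution) at the end for north-west, south-west, north-east, in this order
* how that number moves from the first to the last of them (falls, then rises / falls all the way / rises all the way / rises, then falls / hardly changes)

Both earlier flasks hold 0.25 M of solid substrate. At 20.0 min teal reads 28% and ochre 35%. Raising the coupling partner by a factor of 1.29 raises target by 1.25, so the step looks first order in coupling partner.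

Now suppose c(dissolved substrate) climbs in proportion to time. Coupling partner then decays in a pseudo-first-order way, with a rate constant that grows with t. Integrating gives the fraction of partner turned into target as one minus the exponential of minus the square of t/τ. Here τ is the lag time, the time scale of that square law.

Teal's last reading gives τ = 42.3 min, and ochre's gives 43.0 min, two separate readings that nearly coincide. At 30 min the fraction is therefore 39.5%, and for north-west that means c(target) = 0.0888 M.

Two chemists part here. The first holds that the lag is the same over any charge, with a rate “independent of the solid loading”, so target follows the partner charged. That is the forecast: 0.09 M, 0.17 M, 0.33 M, which rises all the way. My own τ gives a little more for north-east, 0.355 M. The second chemist holds that the solid feeds the solution at one pace per volume, whatever lies on the bottom. She further takes dissolved substrate to react as fast as it arrives, so she expects target per volume to follow that supply, a row flat near 0.0888 M.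

The simulation gives 0.0630 M, 0.0789 M, 0.0734 M: the number rises, then falls, turning at 0.61 M. The first chemist's rise holds below that loading, from north-west towards south-west. At north-east the forecast stands 4.50 times above the flask.

    solid substrate ⇌ dissolved substrate, rate k1*(cs1 - [dissolved substrate]) while solid is left; crystals form when [dissolved substrate] > cs1 (solubility = 0.210 M, k = 0.0410 min⁻¹)
    dissolved substrate + coupling partner → target (k = 0.250 M⁻¹ min⁻¹)
    coupling partner + target ⇌ idle adduct, settled at all times (K = 2.30 M⁻¹)

Put back on north-west, τ gives 0.0888 M of target with all forms counted, and that flask holds 0.0812 M. On north-east it gives 0.355 M against 0.178 M, so the lag read there is 64.0 min, longer than τ. Part of the low free target at north-east comes from the low solubility of dissolved substrate, acting together with the length of the run. Taking that solubility limit away turns the shape of the row and lifts free target at north-east from 0.0734 M to 0.646 M, and a run ten times as long lifts it to 0.858 M.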